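**Assumption:** the SMILES is read literally, i.e. the (1R,2R,3aS,5S,8aR) core (azulene numbering, used for all bicyclic compounds below) with a Z side-chain alkene.

**Retrosynthetic overview**
1. Last bond: the tertiary C5–O bond of the bridged γ-lactone, by Markovnikov hydroacyloxylation of a 5-methylidene hydroazulene tert-butyl ester (closes the lactone, sets C5).
2. C1 quaternary centre: alkylation of the bicyclic methyl ester enolate with a C6 triflate made from cis-aconitic anhydride.
3. Seven-membered ring: 7-exo radical closure (C8–C8a) onto a cyclopentene ester; cis fusion follows from the tether.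
4. C3a quaternary centre: γ-allylation, then γ-tert-butoxycarbonylation, of the dianion of the pulegone-derived β-keto ester.
5. Ring order: cyclopentane (chiral pool) → cycloheptane → lactone.

**Route**

Step 1
Reactants: 1 (R)-(+)-pulegone
Product: 3 methyl (5R)-5-methyl-2-(propan-2-ylidene)cyclopentane-1-carboxylate (methyl pulegenate; C1 epimers), via pulegone dibromide 2 (not isolated)
Conditions: Br2, Et2O, 0 °C; then NaOMe, MeOH, reflux
Reagents that add atoms: sodium methoxide, C[O-].[Na+]
Why: Bromination of the enone alkene followed by Favorskii ring contraction gives the cyclopentane ester and leaves the methyl-bearing stereocentre (the only one taken from the chiral pool) untouched.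

Step 2
Reactants: 3 methyl pulegenate
Product: 4 methyl (1S,2R)-2-methyl-5-oxocyclopentane-1-carboxylate
Conditions: O3, CH2Cl2–MeOH, −78 °C; then Me2S, −78 °C → rt
Reagents that add atoms: ozone, [O-][O+]=O
Why: Ozonolysis of the tetrasubstituted alkene gives the β-keto ester, which settles as the trans epimer by enolisation.

Step 3
Reactants: 5 3-chloro-2-(chloromethyl)prop-1-ene
Product: 6 2-(chloromethyl)penta-1,4-diene
Conditions: CH2=CHMgBr (0.4 equiv), CuI (4 mol %), THF, −30 → 0 °C
Reagents that add atoms: vinylmagnesium bromide, C=C[Mg]Br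
Why: Copper-catalysed allylic substitution of one chloride (SN2 and SN2′ give the same product); excess dichloride suppresses double substitution.

Step 4
Reactants: 4 methyl (1S,2R)-2-methyl-5-oxocyclopentane-1-carboxylate; 6 2-(chloromethyl)penta-1,4-diene
Product: 7 methyl (2R)-2-methyl-4-(2-methylidenepent-4-en-1-yl)-5-oxocyclopentane-1-carboxylate (C1 and C4 epimers)
Conditions: LiN(iPr)2 (2.1 equiv), THF, 0 °C; then 6, −78 → 0 °C
Reagents that add atoms: none
Why: Weiler dianion alkylation places the allyl chain on the γ carbon only; the new stereocentre is re-enolised in step 5 and does not matter.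

Step 5
Reactants: 7 methyl (2R)-2-methyl-4-(2-methylidenepent-4-en-1-yl)-5-oxocyclopentane-1-carboxylate
Product: 9 1-tert-butyl 3-methyl (1S,4R)-4-methyl-1-(2-methylidenepent-4-en-1-yl)-2-[(trifluoromethanesulfonyl)oxy]cyclopent-2-ene-1,3-dicarboxylate, via keto diester 8 (not isolated)
Conditions: LiN(iPr)2 (2.2 equiv), THF, −78 → 0 °C; Boc2O, −78 °C; then PhNTf2, −78 °C → rt
Reagents that add atoms: di-tert-butyl dicarbonate, CC(C)(C)OC(=O)OC(=O)OC(C)(C)C; N-phenylbis(trifluoromethanesulfonimide), O=S(=O)(N(c1ccccc1)S(=O)(=O)C(F)(F)F)C(F)(F)F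
Why: A second Weiler dianion is C-acylated at the γ carbon anti to the ring methyl (1,3-induction; allylic strain with the planar enolate holds the methyl pseudo-axial), which sets the quaternary centre with the chain cis to methyl, and the remaining β-keto ester enolate is trapped as its enol triflate.

Step 6
Reactants: 9 enol triflate
Product: 10 1-tert-butyl 3-methyl (1S,4R)-4-methyl-1-(2-methylidenepent-4-en-1-yl)cyclopent-2-ene-1,3-dicarboxylate
Conditions: Pd(PPh3)4 (5 mol %), LiCl, Bu3SnH, THF, 0 °C
Reagents that add atoms: none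
Why: Palladium-catalysed hydride transfer to an enol triflate (Stille-type reduction) gives the cyclopentene ester; fast transmetalation from tin at 0 °C is chosen to outrun Heck addition to the pendant alkenes.

Step 7
Reactants: 10 cyclopentene diester
Product: 12 3a-tert-butyl 1-methyl (2R,3aS,8aR)-2-methyl-5-methylidenedecahydroazulene-1,3a-dicarboxylate (C1 epimers), via alkyl catecholborane 11 (not isolated)
Conditions: catecholborane (1.1 equiv), MeC(O)NMe2 (10 mol %), CH2Cl2, 0 °C → rt; then 4-tert-butylcatechol (1.5 equiv, syringe pump), tBuON=NOtBu (5 mol %), PhH (5 mM), 70 °C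
Reagents that add atoms: none
Why: Proposed new method: one-pot anti-Markovnikov hydroboration / deboronative radical 7-exo-trig Giese cyclisation — catecholborane adds only to the monosubstituted alkene, an aryloxyl radical from the catechol displaces the primary alkyl radical at boron, this radical adds to the enoate β carbon from the face of its own tether (cis ring fusion, C8a–H set), and the α-ester radical takes H from the catechol to carry the chain; the closest known chemistry is the hydroboration / radical protodeboronation and deboronative conjugate addition of B-alkylcatecholboranes, not yet shown for a seven-membered ring closure onto an enoate.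

Step 8
Reactants: 13 cis-aconitic anhydride
Product: 14 trimethyl (Z)-prop-1-ene-1,2,3-tricarboxylate (trimethyl cis-aconitate)
Conditions: MeOH, H2SO4 (cat.), 40 °C
Reagents that add atoms: methanol, CO
Why: Anhydride methanolysis and Fischer esterification at mild temperature keep the Z geometry.

Step 9
Reactants: 14 trimethyl cis-aconitate
Product: 15 (2Z)-2-(2-hydroxyethyl)but-2-ene-1,4-diol
Conditions: iBu2AlH (7 equiv), CH2Cl2, −78 → 0 °C; Rochelle salt work-up
Reagents that add atoms: none
Why: 1,2-Reduction of the three esters by the aluminium hydride leaves the alkene and its geometry intact.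

Step 10
Reactants: 15 (2Z)-2-(2-hydroxyethyl)but-2-ene-1,4-diol
Product: 16 2-(2,2-dimethyl-4,7-dihydro-1,3-dioxepin-5-yl)ethan-1-ol
Conditions: Me2C(OMe)2, PPTS (cat.), CH2Cl2, rt
Reagents that add atoms: 2,2-dimethoxypropane, COC(C)(C)OC
Why: Acetalisation favours the cis-butenediol unit, preorganised for the seven-membered acetonide, and leaves the homoallylic alcohol free.

Step 11
Reactants: 12 bicyclic diester; 16 2-(2,2-dimethyl-4,7-dihydro-1,3-dioxepin-5-yl)ethan-1-ol
Product: 18 3a-tert-butyl 1-methyl (1R,2R,3aS,8aS)-1-[2-(2,2-dimethyl-4,7-dihydro-1,3-dioxepin-5-yl)ethyl]-2-methyl-5-methylidenedecahydroazulene-1,3a-dicarboxylate, via side-chain triflate 17 (not isolated)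
Conditions: 16, Tf2O, 2,6-lutidine, CH2Cl2, −78 °C (used at once); 12, LiN(iPr)2, THF–DMPU, −78 °C; combine, −78 → −30 °C
Reagents that add atoms: none
Why: Ester enolate alkylation with a primary triflate occurs on the convex face, anti to both the C2 methyl and the C8 ring carbon, which sets C1 with the ester cis to methyl.

Step 12
Reactants: 18 alkylated diester
Product: 19 tert-butyl (1R,2R,3aS,8aR)-1-[2-(2,2-dimethyl-4,7-dihydro-1,3-dioxepin-5-yl)ethyl]-1-(hydroxymethyl)-2-methyl-5-methylidenedecahydroazulene-3a-carboxylate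
Conditions: LiBH4, THF, MeOH (1 equiv), 0 → 50 °C
Reagents that add atoms: none
Why: Chemoselective borohydride reduction takes the methyl ester; the tert-butyl ester on the quaternary carbon is inert, and it cannot lactonise onto the new alcohol because the two groups are trans.

Step 13
Reactants: 19 hydroxy tert-butyl ester
Product: 21 (1R,2R,3aS,5S,8aR)-1-[(3Z)-5-hydroxy-3-(hydroxymethyl)pent-3-en-1-yl]-1-(hydroxymethyl)-2,5-dimethyldecahydro-5,3a-(epoxymethano)azulen-10-one (CNP0216031.1), via acetonide lactone 20 (not isolated)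
Conditions: [N,N′-bis(3,5-di-tert-butylsalicylidene)ethane-1,2-diaminato]cobalt (3 mol %), N-fluoro-2,4,6-trimethylpyridinium tetrafluoroborate (1.3 equiv), (Me2SiH)2O (1.3 equiv), PhCF3, 0 °C → rt; then 1 M aq. HCl, THF, rt
Reagents that add atoms: none
Why: Mukaiyama-type hydrogen-atom-transfer / radical-polar crossover hydroacyloxylation — cobalt hydride adds H to the 1,1-disubstituted alkene in preference to the trisubstituted one, the oxidised tertiary centre is captured by the ester carbonyl on the only face it can reach (forming the C5–O bond and fixing C5) with loss of isobutene, and dilute acid then frees the diol.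

**Compound list**
1 | (R)-(+)-pulegone | C[C@@H]1CCC(=C(C)C)C(=O)C1 | starting material
2 | (5R)-2-bromo-2-(2-bromopropan-2-yl)-5-methylcyclohexan-1-one (C2 epimers) | C[C@@H]1CCC(Br)(C(C)(C)Br)C(=O)C1 | intermediate
3 | methyl (5R)-5-methyl-2-(propan-2-ylidene)cyclopentane-1-carboxylate (C1 epimers) | C[C@@H]1CCC(=C(C)C)C1C(=O)OC | intermediate
4 | methyl (1S,2R)-2-methyl-5-oxocyclopentane-1-carboxylate | C[C@@H]1CCC(=O)[C@H]1C(=O)OC | intermediate
5 | 3-chloro-2-(chloromethyl)prop-1-ene | C=C(CCl)CCl | starting material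
6 | 2-(chloromethyl)penta-1,4-diene | C=CCC(=C)CCl | intermediate
7 | methyl (2R)-2-methyl-4-(2-methylidenepent-4-en-1-yl)-5-oxocyclopentane-1-carboxylate (C1, C4 epimers) | C[C@@H]1CC(CC(=C)CC=C)C(=O)C1C(=O)OC | intermediate
8 | 1-tert-butyl 3-methyl (1S,4R)-4-methyl-1-(2-methylidenepent-4-en-1-yl)-2-oxocyclopentane-1,3-dicarboxylate (C3 epimers/enol) | C[C@@H]1C[C@@](CC(=C)CC=C)(C(=O)OC(C)(C)C)C(=O)C1C(=O)OC | intermediate
9 | 1-tert-butyl 3-methyl (1S,4R)-4-methyl-1-(2-methylidenepent-4-en-1-yl)-2-[(trifluoromethanesulfonyl)oxy]cyclopent-2-ene-1,3-dicarboxylate | C[C@@H]1C[C@@](CC(=C)CC=C)(C(=O)OC(C)(C)C)C(OS(=O)(=O)C(F)(F)F)=C1C(=O)OC | intermediate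
10 | 1-tert-butyl 3-methyl (1S,4R)-4-methyl-1-(2-methylidenepent-4-en-1-yl)cyclopent-2-ene-1,3-dicarboxylate | C[C@@H]1C[C@@](CC(=C)CC=C)(C(=O)OC(C)(C)C)C=C1C(=O)OC | intermediate
11 | 1-tert-butyl 3-methyl (1S,4R)-1-[5-(1,3,2-benzodioxaborol-2-yl)-2-methylidenepentyl]-4-methylcyclopent-2-ene-1,3-dicarboxylate | C[C@@H]1C[C@@](CC(=C)CCCB2Oc3ccccc3O2)(C(=O)OC(C)(C)C)C=C1C(=O)OC | intermediate
12 | 3a-tert-butyl 1-methyl (2R,3aS,8aR)-2-methyl-5-methylidenedecahydroazulene-1,3a-dicarboxylate (cis-fused; C1 epimers) | C[C@@H]1C[C@]2(C(=O)OC(C)(C)C)CC(=C)CCC[C@@H]2C1C(=O)OC | intermediate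
13 | cis-aconitic anhydride, (2,5-dioxo-2,5-dihydrofuran-3-yl)acetic acid | O=C(O)CC1=CC(=O)OC1=O | starting material
14 | trimethyl (Z)-prop-1-ene-1,2,3-tricarboxylate | COC(=O)C/C(=C/C(=O)OC)C(=O)OC | intermediate
15 | (2Z)-2-(2-hydroxyethyl)but-2-ene-1,4-diol | OCC/C(=C/CO)CO | intermediate
16 | 2-(2,2-dimethyl-4,7-dihydro-1,3-dioxepin-5-yl)ethan-1-ol | OCCC1=CCOC(C)(C)OC1 | intermediate
17 | 2-(2,2-dimethyl-4,7-dihydro-1,3-dioxepin-5-yl)ethyl trifluoromethanesulfonate | O=S(=O)(OCCC1=CCOC(C)(C)OC1)C(F)(F)F | intermediate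
18 | 3a-tert-butyl 1-methyl (1R,2R,3aS,8aS)-1-[2-(2,2-dimethyl-4,7-dihydro-1,3-dioxepin-5-yl)ethyl]-2-methyl-5-methylidenedecahydroazulene-1,3a-dicarboxylate | C[C@@H]1C[C@]2(C(=O)OC(C)(C)C)CC(=C)CCC[C@@H]2[C@@]1(C(=O)OC)CCC3=CCOC(C)(C)OC3 | intermediate
19 | tert-butyl (1R,2R,3aS,8aR)-1-[2-(2,2-dimethyl-4,7-dihydro-1,3-dioxepin-5-yl)ethyl]-1-(hydroxymethyl)-2-methyl-5-methylidenedecahydroazulene-3a-carboxylate | C[C@@H]1C[C@]2(C(=O)OC(C)(C)C)CC(=C)CCC[C@@H]2[C@@]1(CO)CCC3=CCOC(C)(C)OC3 | intermediate
20 | (1R,2R,3aS,5S,8aR)-1-[2-(2,2-dimethyl-4,7-dihydro-1,3-dioxepin-5-yl)ethyl]-1-(hydroxymethyl)-2,5-dimethyldecahydro-5,3a-(epoxymethano)azulen-10-one | C[C@@H]1C[C@]23C[C@](C)(CCC[C@@H]2[C@@]1(CO)CCC4=CCOC(C)(C)OC4)OC3=O | intermediate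
21 | (1R,2R,3aS,5S,8aR)-1-[(3Z)-5-hydroxy-3-(hydroxymethyl)pent-3-en-1-yl]-1-(hydroxymethyl)-2,5-dimethyldecahydro-5,3a-(epoxymethano)azulen-10-one (CNP0216031.1) | C[C@@H]1C[C@]23C[C@](C)(CCC[C@@H]2[C@@]1(CO)CC/C(=C/CO)CO)OC3=O | target

**Step count:** 13 steps in total. The longest linear sequence is 9 steps (1, 2, 4, 5, 6, 7, 11, 12, 13).

**Three steps most likely to fail**

Step 5 — the diastereoselectivity at the new quaternary carbon rests on 1,3-induction alone, and O-acylation may compete. The fallback sets out from 4 and comes back at 9. The dianion of 4 is first tert-butoxycarbonylated at the unsubstituted γ methylene (LiN(iPr)2, Boc2O) to give 1-tert-butyl 3-methyl (4R)-4-methyl-2-oxocyclopentane-1,3-dicarboxylate F1. F1 is then allylated with chloride 6 at its less hindered α carbon under Tsuji–Trost conditions (Pd2(dba)3, chiral DACH-phenyl bisphosphine ligand, Cs2CO3, CH2Cl2), so that the ligand rather than the substrate fixes the quaternary centre; this gives 8. Sodium enolate formation (NaH) and PhNTf2 then give 9.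

Step 7 (the proposed new step) — premature reduction of the alkyl radical, 1,5-hydrogen transfer from the allylic CH2, or hydroboration of the methylidene group may intervene. The fallback sets out from 10 and comes back at 12. 9-BBN hydroborates the monosubstituted alkene selectively, and NaOMe/I2 converts the borane into 1-tert-butyl 3-methyl (1S,4R)-1-(5-iodo-2-methylidenepentyl)-4-methylcyclopent-2-ene-1,3-dicarboxylate F2. Slow addition of (Me3Si)3SiH with AIBN in benzene at 80 °C then closes the ring by a conventional iodine-abstraction 7-exo radical cyclisation to 12, with the same tether-controlled cis fusion.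

Step 11 — SN2 alkylation of a hindered, fully substituted enolate may lose to elimination of the homoallylic triflate. The fallback sets out from 12 and comes back at 21. The lithium enolate of 12 is added in a vinylogous (1,6) Michael reaction to 4-ethenylfuran-2(5H)-one; protonation to the conjugated butenolide gives 3a-tert-butyl 1-methyl (1R,2R,3aS,8aS)-2-methyl-5-methylidene-1-[2-(5-oxo-2,5-dihydrofuran-3-yl)ethyl]decahydroazulene-1,3a-dicarboxylate F3. iBu2AlH reduces the butenolide to the Z-diol and the methyl ester to the hydroxymethyl group, giving tert-butyl (1R,2R,3aS,8aR)-1-[(3Z)-5-hydroxy-3-(hydroxymethyl)pent-3-en-1-yl]-1-(hydroxymethyl)-2-methyl-5-methylidenedecahydroazulene-3a-carboxylate F4. The cobalt-catalysed hydroacyloxylation of step 13 (no acid stage) then gives 21.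

**Further compounds**
F1 | step 5 | 1-tert-butyl 3-methyl (4R)-4-methyl-2-oxocyclopentane-1,3-dicarboxylate | C[C@@H]1CC(C(=O)OC(C)(C)C)C(=O)C1C(=O)OC
F2 | step 7 | 1-tert-butyl 3-methyl (1S,4R)-1-(5-iodo-2-methylidenepentyl)-4-methylcyclopent-2-ene-1,3-dicarboxylate | C[C@@H]1C[C@@](CC(=C)CCCI)(C(=O)OC(C)(C)C)C=C1C(=O)OC
F3 | step 11 | 3a-tert-butyl 1-methyl (1R,2R,3aS,8aS)-2-methyl-5-methylidene-1-[2-(5-oxo-2,5-dihydrofuran-3-yl)ethyl]decahydroazulene-1,3a-dicarboxylate | C[C@@H]1C[C@]2(C(=O)OC(C)(C)C)CC(=C)CCC[C@@H]2[C@@]1(C(=O)OC)CCC3=CC(=O)OC3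
F4 | step 11 | tert-butyl (1R,2R,3aS,8aR)-1-[(3Z)-5-hydroxy-3-(hydroxymethyl)pent-3-en-1-yl]-1-(hydroxymethyl)-2-methyl-5-methylidenedecahydroazulene-3a-carboxylate | C[C@@H]1C[C@]2(C(=O)OC(C)(C)C)CC(=C)CCC[C@@H]2[C@@]1(CO)CC/C(=C/CO)CO
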